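## Retrosynthetic overview

1. Both heterocycles are closed last, in one acid operation on an open-chain seco compound: the dihydropyranone by O1–C2 lactonisation of a Z-hydroxy ester, and flavanone ring C by C4–C4a Houben–Hoesch acylation with a nitrile.
2. The seco compound comes from a Friedel–Crafts opening (inversion at the benzylic carbon) of a trans-epoxide by a symmetric resorcinol ether that already carries the (S)-O–CH(Ph)CH2CN arm, so only the 6-substituted flavanone can result.
3. The epoxide fragment comes from Z-olefination ⇐ ozonolysis ⇐ Shi epoxidation ⇐ syn-selective silyloxyallylboration of cinnamaldehyde.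
4. The aryl ether comes from Mitsunobu inversion of (R)-3-hydroxy-3-phenylpropanenitrile with phloroglucinol.
5. Ring order: oxirane (step 2, opened in step 6), then the lactone and ring C together (step 7).

Assumption: allyl tert-butyldimethylsilyl ether, (3R)-3-hydroxy-3-phenylpropanenitrile, the tert-butyl Still–Gennari phosphonate and the Shi ketone of the L series are taken as catalogue items.

## Route

Step 1
Reactants: 1 (E)-cinnamaldehyde; 2 allyl tert-butyldimethylsilyl ether
Product: 6 (3S,4S,E)-4-[(tert-butyldimethylsilyl)oxy]-1-phenylhexa-1,5-dien-3-ol, via allyllithium 3 (not isolated), via allylborane 4 (not isolated), via borinate 5 (not isolated)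
Conditions: 2, sec-butyllithium, THF, −78 °C; (+)-B-methoxydiisopinocampheylborane [from (−)-α-pinene], −78 °C; BF3·OEt2; then 1, −78 °C; pH 7 phosphate buffer, H2O2, MeOH, 0 °C
Reagents that add atoms: none
Why: Proposed new method: the silyloxy analogue of Brown's (Z)-γ-alkoxyallyl(diisopinocampheyl)borane should form because the lithiated allyl silyl ether, which is known to be trapped by Bu3SnCl at −78 °C, should be trapped likewise by the borinate before 1,2-silyl migration, and the Z-allylborane should then add through a chair Zimmerman–Traxler transition state (closest known reaction: Brown γ-(methoxymethoxy)allylboration), the Z-geometry giving the syn 3,4-relationship and the isopinocampheyl groups directing attack to the Re face of the aldehyde to set 3S,4S.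

Step 2
Reactants: 6 (3S,4S,E)-4-[(tert-butyldimethylsilyl)oxy]-1-phenylhexa-1,5-dien-3-ol
Product: 7 (1S,2S)-2-[(tert-butyldimethylsilyl)oxy]-1-[(2S,3S)-3-phenyloxiran-2-yl]but-3-en-1-ol
Conditions: 1,2:4,5-di-O-isopropylidene-β-L-erythro-2,3-hexodiulo-2,6-pyranose (0.3 equiv), KHSO5 (Oxone), K2CO3, Bu4NHSO4, MeCN–CH2(OMe)2–aqueous Na2B4O7 buffer, 0 °C
Reagents that add atoms: potassium peroxymonosulfate, [K+].[O-]S(=O)(=O)OO
Why: Shi asymmetric epoxidation, in which the chiral dioxirane attacks only the electron-rich trans-styryl alkene (the terminal vinyl group is slow) through a spiro transition state, so the ketone of the L series delivers oxygen to the face that gives the (2S,3S)-oxirane under catalyst control.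

Step 3
Reactants: 7 (1S,2S)-2-[(tert-butyldimethylsilyl)oxy]-1-[(2S,3S)-3-phenyloxiran-2-yl]but-3-en-1-ol
Product: 9 (2R,3S)-2-[(tert-butyldimethylsilyl)oxy]-3-hydroxy-3-[(2S,3S)-3-phenyloxiran-2-yl]propanal, via ozonide 8 (not isolated)
Conditions: O3, CH2Cl2, −78 °C; then PPh3, −78 → 20 °C
Reagents that add atoms: ozone, [O-][O+]=O
Why: Ozonolysis with reductive work-up cleaves the only remaining alkene to the aldehyde without touching the epoxide, silyl ether or any stereocentre (the descriptor at C2 changes only because the priorities change).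

Step 4
Reactants: 9 (2R,3S)-2-[(tert-butyldimethylsilyl)oxy]-3-hydroxy-3-[(2S,3S)-3-phenyloxiran-2-yl]propanal; 10 tert-butyl 2-[bis(2,2,2-trifluoroethoxy)phosphoryl]acetate
Product: 11 tert-butyl (2Z,4S,5S)-4-[(tert-butyldimethylsilyl)oxy]-5-hydroxy-5-[(2S,3S)-3-phenyloxiran-2-yl]pent-2-enoate
Conditions: 10, KN(SiMe3)2, 18-crown-6, THF, −78 °C; then crude 9, −78 °C
Reagents that add atoms: none
Why: Still–Gennari modification of the Horner–Wadsworth–Emmons olefination gives the Z-enoate under kinetic control, the phosphonate anion being too weak a base to deprotonate the free hydroxyl and the tert-butyl ester resisting lactonisation, so the chain stays open and no stereocentre is affected.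

Step 5
Reactants: 12 phloroglucinol; 13 (3R)-3-hydroxy-3-phenylpropanenitrile
Product: 14 (3S)-3-(3,5-dihydroxyphenoxy)-3-phenylpropanenitrile
Conditions: 12 (3 equiv), PPh3, DIAD, THF, 0 → 20 °C
Reagents that add atoms: none
Why: Mitsunobu etherification, in which the phenol displaces the activated benzylic alcohol by SN2 with inversion to set the S centre that becomes C2 of the flavanone, the excess of the symmetric triphenol favouring the mono-ether.

Step 6
Reactants: 11 tert-butyl (2Z,4S,5S)-4-[(tert-butyldimethylsilyl)oxy]-5-hydroxy-5-[(2S,3S)-3-phenyloxiran-2-yl]pent-2-enoate; 14 (3S)-3-(3,5-dihydroxyphenoxy)-3-phenylpropanenitrile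
Product: 15 tert-butyl (2Z,4S,5S,6R,7S)-4-[(tert-butyldimethylsilyl)oxy]-7-{4-[(1S)-2-cyano-1-phenylethoxy]-2,6-dihydroxyphenyl}-5,6-dihydroxy-7-phenylhept-2-enoate
Conditions: 14 (3 equiv), (CF3)2CHOH, 35 °C
Reagents that add atoms: none
Why: Friedel–Crafts ring opening of an aryl epoxide promoted by hexafluoroisopropanol, in which the hydrogen-bond-activated oxirane is attacked at the benzylic carbon in a borderline SN2 process with inversion (giving 7S, while C6 keeps its oxygen and configuration) by the ring carbon between the two hydroxyls, the two positions next to the bulky secondary ether being shielded.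

Step 7
Reactants: 15 tert-butyl (2Z,4S,5S,6R,7S)-4-[(tert-butyldimethylsilyl)oxy]-7-{4-[(1S)-2-cyano-1-phenylethoxy]-2,6-dihydroxyphenyl}-5,6-dihydroxy-7-phenylhept-2-enoate
Product: 18 (2S)-5,7-dihydroxy-6-{(1S,2R)-2-hydroxy-2-[(2R,3S)-3-hydroxy-6-oxo-3,6-dihydro-2H-pyran-2-yl]-1-phenylethyl}-2-phenylchroman-4-one, via lactone nitrile 16 (not isolated), via ketiminium chloride 17 (not isolated)
Conditions: ZnCl2, HCl (g), Et2O–1,4-dioxane, 0 °C, 16 h; then H2O–THF, 45 °C
Reagents that add atoms: water, O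
Why: Proposed new method: under anhydrous HCl/ZnCl2 the tert-butyl Z-ester should first lactonise onto the free 5-hydroxyl to the six-membered ring while the neighbouring 4-oxygen is still silylated (so no butenolide can form), the nitrile should then, as its nitrilium or imidoyl chloride, acylate the electron-rich ring ortho to the ether oxygen (both ortho positions are equivalent, so only the 6-substituted chromanone arises), and water finally hydrolyses the ketiminium salt and the silyl ether (closest known reactions: intramolecular Houben–Hoesch cyclisation of 3-aryloxypropanenitriles to chroman-4-ones and acid-catalysed lactonisation of Z-5-hydroxy-2-enoates), no stereocentre being formed or broken.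

## Compound list

1 | (E)-cinnamaldehyde | O=C/C=C/c1ccccc1 | starting material
2 | allyl tert-butyldimethylsilyl ether | C=CCO[Si](C)(C)C(C)(C)C | starting material
3 | (Z)-3-[(tert-butyldimethylsilyl)oxy]allyllithium | [Li]C/C=C\O[Si](C)(C)C(C)(C)C | intermediate
4 | [(Z)-3-[(tert-butyldimethylsilyl)oxy]allyl]diisopinocampheylborane (isopinocampheyl groups from (−)-α-pinene) | CC(C)(C)[Si](C)(C)O/C=C\CB([C@H]1C[C@H]2C[C@@H]([C@@H]1C)C2(C)C)[C@H]1C[C@H]2C[C@@H]([C@@H]1C)C2(C)C | intermediate
5 | (3S,4S,E)-4-[(tert-butyldimethylsilyl)oxy]-1-phenylhexa-1,5-dien-3-yl diisopinocampheylborinate | O([C@@H](/C=C/c1ccccc1)[C@@H](O[Si](C)(C)C(C)(C)C)C=C)B([C@H]1C[C@H]2C[C@@H]([C@@H]1C)C2(C)C)[C@H]1C[C@H]2C[C@@H]([C@@H]1C)C2(C)C | intermediate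
6 | (3S,4S,E)-4-[(tert-butyldimethylsilyl)oxy]-1-phenylhexa-1,5-dien-3-ol | O[C@@H](/C=C/c1ccccc1)[C@@H](O[Si](C)(C)C(C)(C)C)C=C | intermediate
7 | (1S,2S)-2-[(tert-butyldimethylsilyl)oxy]-1-[(2S,3S)-3-phenyloxiran-2-yl]but-3-en-1-ol | O[C@@H]([C@@H]1O[C@H]1c1ccccc1)[C@@H](O[Si](C)(C)C(C)(C)C)C=C | intermediate
8 | (1S,2R)-2-[(tert-butyldimethylsilyl)oxy]-1-[(2S,3S)-3-phenyloxiran-2-yl]-2-(1,2,4-trioxolan-3-yl)ethan-1-ol (both epimers at the trioxolane carbon) | O[C@@H]([C@@H]1O[C@H]1c1ccccc1)[C@@H](O[Si](C)(C)C(C)(C)C)C1OCOO1 | intermediate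
9 | (2R,3S)-2-[(tert-butyldimethylsilyl)oxy]-3-hydroxy-3-[(2S,3S)-3-phenyloxiran-2-yl]propanal | O[C@@H]([C@@H]1O[C@H]1c1ccccc1)[C@@H](O[Si](C)(C)C(C)(C)C)C=O | intermediate
10 | tert-butyl 2-[bis(2,2,2-trifluoroethoxy)phosphoryl]acetate | CC(C)(C)OC(=O)CP(=O)(OCC(F)(F)F)OCC(F)(F)F | starting material
11 | tert-butyl (2Z,4S,5S)-4-[(tert-butyldimethylsilyl)oxy]-5-hydroxy-5-[(2S,3S)-3-phenyloxiran-2-yl]pent-2-enoate | O[C@@H]([C@@H]1O[C@H]1c1ccccc1)[C@@H](O[Si](C)(C)C(C)(C)C)/C=C\C(=O)OC(C)(C)C | intermediate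
12 | phloroglucinol | Oc1cc(O)cc(O)c1 | starting material
13 | (3R)-3-hydroxy-3-phenylpropanenitrile | N#CC[C@@H](O)c1ccccc1 | starting material
14 | (3S)-3-(3,5-dihydroxyphenoxy)-3-phenylpropanenitrile | N#CC[C@H](Oc1cc(O)cc(O)c1)c1ccccc1 | intermediate
15 | tert-butyl (2Z,4S,5S,6R,7S)-4-[(tert-butyldimethylsilyl)oxy]-7-{4-[(1S)-2-cyano-1-phenylethoxy]-2,6-dihydroxyphenyl}-5,6-dihydroxy-7-phenylhept-2-enoate | CC(C)(C)OC(=O)/C=C\[C@H](O[Si](C)(C)C(C)(C)C)[C@@H](O)[C@H](O)[C@@H](c1ccccc1)c1c(O)cc(O[C@@H](CC#N)c2ccccc2)cc1O | intermediate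
16 | (3S)-3-(4-{(1S,2R)-2-[(2S,3S)-3-[(tert-butyldimethylsilyl)oxy]-6-oxo-3,6-dihydro-2H-pyran-2-yl]-2-hydroxy-1-phenylethyl}-3,5-dihydroxyphenoxy)-3-phenylpropanenitrile | O=C1C=C[C@H](O[Si](C)(C)C(C)(C)C)[C@H]([C@H](O)[C@@H](c2ccccc2)c2c(O)cc(O[C@@H](CC#N)c3ccccc3)cc2O)O1 | intermediate
17 | (2S)-6-{(1S,2R)-2-[(2S,3S)-3-[(tert-butyldimethylsilyl)oxy]-6-oxo-3,6-dihydro-2H-pyran-2-yl]-2-hydroxy-1-phenylethyl}-5,7-dihydroxy-2-phenylchroman-4-iminium chloride | O=C1C=C[C@H](O[Si](C)(C)C(C)(C)C)[C@H]([C@H](O)[C@@H](c2ccccc2)c2c(O)cc3c(c2O)C(=[NH2+])C[C@@H](c2ccccc2)O3)O1.[Cl-] | intermediate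
18 | (2S)-5,7-dihydroxy-6-{(1S,2R)-2-hydroxy-2-[(2R,3S)-3-hydroxy-6-oxo-3,6-dihydro-2H-pyran-2-yl]-1-phenylethyl}-2-phenylchroman-4-one | O=C1C=C[C@H](O)[C@H]([C@H](O)[C@@H](c2ccccc2)c2c(O)cc3c(c2O)C(=O)C[C@@H](c2ccccc2)O3)O1 | target

## Step count

Total steps: 7. Longest linear sequence: 6 (steps 1, 2, 3, 4, 6, 7).

## Steps most likely to fail, with fallbacks

Step 1 may fail if the lithiated silyl ether rearranges (silyl shift from oxygen to carbon) before it reaches boron, or if the silyloxy reagent is less selective than its alkoxy relatives. The fallback sets out from 1 and returns at 6. It uses the established Brown reagent made from allyl methoxymethyl ether and the same borinate, which gives (3S,4S,E)-4-(methoxymethoxy)-1-phenylhexa-1,5-dien-3-ol F1. The free hydroxyl is silylated with Et3SiCl and imidazole to triethyl{[(3S,4S,E)-4-(methoxymethoxy)-1-phenylhexa-1,5-dien-3-yl]oxy}silane F2. The acetal is cleaved with ZnBr2 and propane-1-thiol to (3S,4S,E)-6-phenyl-4-[(triethylsilyl)oxy]hexa-1,5-dien-3-ol F3. The liberated hydroxyl is protected with tert-butyldimethylsilyl triflate and 2,6-lutidine to tert-butyldimethyl{[(3S,4S,E)-6-phenyl-4-[(triethylsilyl)oxy]hexa-1,5-dien-3-yl]oxy}silane F4. Selective removal of the triethylsilyl group with pyridinium p-toluenesulfonate in methanol gives 6.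

Step 6 may fail through C-alkylation next to the ether oxygen, O-alkylation, or acid cleavage of the benzylic aryl ether of 14. The fallback sets out from 11 and returns at 15. Epoxide 11 is opened in hexafluoroisopropanol by phloroglucinol 12 itself, which has three equivalent ring positions and can give only one C-alkylation product, tert-butyl (2Z,4S,5S,6R,7S)-4-[(tert-butyldimethylsilyl)oxy]-5,6-dihydroxy-7-phenyl-7-(2,4,6-trihydroxyphenyl)hept-2-enoate F5. The chiral arm is then attached by Mitsunobu etherification of F5 with alcohol 13 (PPh3, DIAD). This should go at the unhindered hydroxyl para to the new substituent, because the two ortho hydroxyls are flanked by the bulky side chain, and gives 15; the selectivity over the ortho hydroxyls and over activation of the side-chain alcohols is the open point of this fallback.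

Step 7 may fail because the silyl ether is lost before the ester lactonises (butenolide formation). It may also fail because HCl/ZnCl2 ionises the alcohol next to the electron-rich ring, or because the benzylic aryl ether does not survive long enough for the nitrile to cyclise. The fallback sets out from 7 and returns at 16, so that only one ring is closed in the last operation. Alcohol 7 is acylated with acryloyl chloride (iPr2NEt, CH2Cl2, 0 °C) to (1S,2S)-2-[(tert-butyldimethylsilyl)oxy]-1-[(2R,3S)-3-phenyloxiran-2-yl]but-3-en-1-yl prop-2-enoate F6. Ring-closing metathesis with the second-generation Grubbs catalyst, RuCl2(=CHPh)(H2IMes)(PCy3), in CH2Cl2 at 40 °C gives (5S,6S)-5-[(tert-butyldimethylsilyl)oxy]-6-[(2R,3S)-3-phenyloxiran-2-yl]-5,6-dihydro-2H-pyran-2-one F7. Opening of F7 with 14 in hexafluoroisopropanol gives 16. The Houben–Hoesch closure (ZnCl2, HCl, then water) is then run on 16 alone to give 18.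

Further compounds
F1 | step 1 | (3S,4S,E)-4-(methoxymethoxy)-1-phenylhexa-1,5-dien-3-ol | O[C@@H](/C=C/c1ccccc1)[C@@H](OCOC)C=C
F2 | step 1 | triethyl{[(3S,4S,E)-4-(methoxymethoxy)-1-phenylhexa-1,5-dien-3-yl]oxy}silane | CC[Si](CC)(CC)O[C@@H](/C=C/c1ccccc1)[C@@H](OCOC)C=C
F3 | step 1 | (3S,4S,E)-6-phenyl-4-[(triethylsilyl)oxy]hexa-1,5-dien-3-ol | CC[Si](CC)(CC)O[C@@H](/C=C/c1ccccc1)[C@@H](O)C=C
F4 | step 1 | tert-butyldimethyl{[(3S,4S,E)-6-phenyl-4-[(triethylsilyl)oxy]hexa-1,5-dien-3-yl]oxy}silane | CC[Si](CC)(CC)O[C@@H](/C=C/c1ccccc1)[C@@H](O[Si](C)(C)C(C)(C)C)C=C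
F5 | step 6 | tert-butyl (2Z,4S,5S,6R,7S)-4-[(tert-butyldimethylsilyl)oxy]-5,6-dihydroxy-7-phenyl-7-(2,4,6-trihydroxyphenyl)hept-2-enoate | CC(C)(C)OC(=O)/C=C\[C@H](O[Si](C)(C)C(C)(C)C)[C@@H](O)[C@H](O)[C@@H](c1ccccc1)c1c(O)cc(O)cc1O
F6 | step 7 | (1S,2S)-2-[(tert-butyldimethylsilyl)oxy]-1-[(2R,3S)-3-phenyloxiran-2-yl]but-3-en-1-yl prop-2-enoate | C=CC(=O)O[C@@H]([C@@H]1O[C@H]1c1ccccc1)[C@@H](O[Si](C)(C)C(C)(C)C)C=C
F7 | step 7 | (5S,6S)-5-[(tert-butyldimethylsilyl)oxy]-6-[(2R,3S)-3-phenyloxiran-2-yl]-5,6-dihydro-2H-pyran-2-one | O=C1C=C[C@H](O[Si](C)(C)C(C)(C)C)[C@H]([C@@H]2O[C@H]2c2ccccc2)O1
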